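| flask | solid substrate | remark | time |
|---|---|---|---|
| cedar | 0.070 M | run made earlier |  |
| elm | 0.11 M | run made earlier |  |
| flask | 0.050 M |  | 15 h |

| run | time / h | solid substrate / % | starting material / % |
|---|---|---|---|
| cedar | 0.833 | 98.6 | 1.1 |
| cedar | 2.50 | 95.5 | 4.6 |
| cedar | 4.00 | 92.7 | 6.1 |
| cedar | 6.00 | 91.4 | 8.1 |
| cedar | 10.0 | 85.5 | 10.6 |
| cedar | 12.0 | 82.1 | 12.3 |
| elm | 0.833 | 98.8 | 1.0 |
| elm | 2.50 | 95.7 | 1.4 |
| elm | 4.00 | 96.0 | 4.9 |
| elm | 6.00 | 92.5 | 5.8 |
| elm | 10.0 | 89.5 | 7.1 |
| elm | 12.0 | 88.6 | 9.0 |

(scatter of a reading: 1 percentage point)

- given per volume of solution although it is solid: solid substrate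
- steps that have been proposed: starting material <-> intermediate A; starting material <-> intermediate B; intermediate B -> side product; intermediate A <-> intermediate C; intermediate C -> intermediate D; intermediate D -> target; intermediate A -> intermediate D; solid substrate <-> starting material
- at the start none of the solid substrate is in solution
- what has only dissolved of solid substrate counts as not reacted
- what has gone from starting material into another species counts as reacted, even if it can come back
- the reaction counts as stopped when no species that holds the solid substrate changes by six tenths of a point or more over the second half of the time
- starting material means what is dissolved; the solid is not counted in it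

- which holds at 15 h: what has brought the reaction to rest, or that it has not come to rest (for what has run out or reacted, a solid counts together with what of it has only dissolved) (it is still moving / all of the solid substrate has reacted / forward and back rates have come level)
- part of the solid substrate that has turned into other species by 15 h (what has only dissolved does not count)
- starting material at 15 h, in percent of the solid substrate charged

0.00104 M/h is what left the solid per hour in the cedar run up to 12.0 h. The elm run, with its larger charge, gave 0.00104 M/h. So freeze that rate, a zero-order release. For this flask, rate times time over charge gives 31.3%: this is the off-solid share, the part of the charge you expect to have left the solid by then. It is below one, so you expect solid left and a flask still moving.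

Is one number enough? It gives the sum of dissolved and reacted, not the split between them. Of what had left the solid by 12.0 h, the readings show 21.1% gone on in elm and 31.3% in cedar, loosely at a scatter of 1 percentage point. My own reckoning therefore puts conversion in this flask at 6.60% to 9.80%.

The forecast says it is still moving, with conversion 10% and starting material 21%, on the ground that “Dissolution therefore doesn't depend on the charge”.

This flask gives conversion 13.2% and starting material 18.8%, and it is still moving. Their sum is 32.0% against the share of 31.3%, while the conversion lies above my range and inside the forecast's 6% to 15%.

    starting material ⇌ intermediate A (K = 1.55, k = 1.57 × 10⁻⁵ /s)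
    starting material ⇌ intermediate B (K = 0.490, k = 8.10 × 10⁻⁶ /s)
    intermediate B → side product (k = 3.35 × 10⁻⁴ /s)
    intermediate A ⇌ intermediate C (K = 0.204, k = 6.41 × 10⁻⁶ /s)
    intermediate C → intermediate D (k = 1.33 × 10⁻⁵ /s)
    intermediate D → target (k = 2.71 × 10⁻⁵ /s)
    intermediate A → intermediate D (k = 5.67 × 10⁻⁶ /s)
    solid substrate ⇌ starting material, rate k8*(cs8 - [starting material]) while solid is left; crystals form when [starting material] > cs8 (solubility = 42.0 mM, k = 8.19 × 10⁻⁶ /s)

In this flask, [starting material] reached 0.00940 M at 15 h, below the saturation value of 42 mM. The dissolving rate, 8.19 × 10⁻⁶ /s times the gap between saturation and [starting material], went from 0.00124 M/h at the start to 9.61 × 10⁻⁴ M/h at 15 h. For the neighbour charged with 0.020 M, the share comes to 78.0%; the computed flask has 80.0% off the solid.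

The numbers in the tables were generated by integration with constants of no real substance, noise included.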